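## Retrosynthetic overview

- Ring labels: A is the trioxygenated ring, B the para-phenylene, C the ring with one OH, D the ortho-phenylene. The outer ring A OH travels as Br, the ring C OH as Cl and the central ring A OH as a MOM ether. All three are unmasked last.
- Key disconnection: the B–CH2CH2–C bond comes from a nitrogen-deletion ring contraction (18 to 17 members) of a CH2–NH–CH2 azacyclophane. That ring is closed from an open dialdehyde and ammonia. It is the only ring closure, since all four benzene rings are bought.
- A–O–B comes from an Ullmann coupling of a symmetric ring A dibromide with 4-hydroxybenzaldehyde. C–O–D comes from SNAr of the ring D phenol on 3-chloro-2-fluorobenzaldehyde.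
- A–CH2CH2–D comes from the benzylic dianion of o-cresol and a quinone methide released from tribrominated p-cresol.
- Carbon sources: p-cresol (twice), o-cresol, 1-chloro-2-fluorobenzene and DMF.

Assumption: the SMILES has no stereodescriptor and the molecule has no stereocentre, and the macrocycle is taken as conformationally mobile, so no asymmetric step is needed.

## Route

Step 1
Reactants: 1 p-cresol (4-methylphenol)
Product: 3 2,6-dibromo-4-(bromomethyl)phenol, via 2,6-dibromo-4-methylphenol 2 (not isolated)
Conditions: Br2 (2.05 equiv), 1,2-dichlorobenzene, 35 °C, 2 h; then Br2 (1.0 equiv), 145 °C, 3 h, N2 sweep; crystallise, use at once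
Reagents that add atoms: bromine, BrBr
Why: Electrophilic aromatic bromination fills both positions ortho to OH, and the third equivalent then enters the only remaining reactive site, the para CH3, by thermal side-chain bromination through the 4-bromodienone/quinone methide–HBr manifold.

Step 2
Reactants: 3 2,6-dibromo-4-(bromomethyl)phenol; 4 o-cresol (2-methylphenol, 2.3 equiv)
Product: 7 2,6-dibromo-4-[2-(2-hydroxyphenyl)ethyl]phenol, via dipotassium o-cresol dianion 5 (not isolated), via 2,6-dibromo-para-quinone methide 6 (not isolated)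
Conditions: 4, n-BuLi/KOtBu (2.0 equiv each per 4), heptane, reflux, 3 h; solid washed with hexane; THF, −78 °C; 3 in THF added over 30 min; to −20 °C; H2O/HCl work-up
Reagents that add atoms: none
Why: This is lateral dimetalation followed by 1,6-conjugate addition: one equivalent of carbanion 5 removes the acidic OH proton of 3, bromide leaves to give 6, and a second equivalent adds through carbon at the exocyclic CH2 with rearomatisation, far faster at −78 °C than bromine–metal exchange.

Step 3
Reactants: 8 1-chloro-2-fluorobenzene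
Product: 10 3-chloro-2-fluorobenzaldehyde, via 3-chloro-2-fluorophenyllithium 9 (not isolated)
Conditions: LiN(iPr)2 (1.05 equiv), THF, −78 °C, 1 h; DMF (1.5 equiv); aq HCl
Reagents that add atoms: N,N-dimethylformamide, CN(C)C=O
Why: Directed ortho-metalation takes the most acidic C–H, next to fluorine, and formylation with DMF puts CHO ortho to F, so ring C gains its benzylic carbon and its SNAr activator in one operation.

Step 4
Reactants: 7 2,6-dibromo-4-[2-(2-hydroxyphenyl)ethyl]phenol; 10 3-chloro-2-fluorobenzaldehyde
Product: 12 3-chloro-2-(2-{2-[3,5-dibromo-4-(methoxymethoxy)phenyl]ethyl}phenoxy)benzaldehyde, via free dibromophenol diaryl ether 11 (not isolated)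
Conditions: K2CO3 (3.5 equiv), DMF, 110 °C, 12 h; then 0 °C, MOMCl (1.5 equiv), to rt
Reagents that add atoms: chloromethyl methyl ether (MOMCl), COCCl
Why: In this SNAr on the ortho-fluorobenzaldehyde only the basic ring D phenoxide attacks, because the 2,6-dibromophenoxide is about four pKa units weaker and doubly hindered, and that phenoxide is then capped in the same pot by O-alkylation with MOMCl.

Step 5
Reactants: 1 p-cresol
Product: 13 4-hydroxybenzaldehyde
Conditions: CoCl2 (1 mol %), NaOH (3.5 equiv), MeOH, O2 (1 atm), 60 °C, 8 h; aq HCl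
Reagents that add atoms: dioxygen, O=O
Why: Cobalt-catalysed aerobic benzylic oxidation of the para-cresolate runs through quinone methide/methanol adducts and stops at the aldehyde, whose phenoxide is deactivated to further oxidation.

Step 6
Reactants: 12 3-chloro-2-(2-{2-[3,5-dibromo-4-(methoxymethoxy)phenyl]ethyl}phenoxy)benzaldehyde (1.3 equiv); 13 4-hydroxybenzaldehyde (1.0 equiv)
Product: 14 3-chloro-2-(2-{2-[3-bromo-5-(4-formylphenoxy)-4-(methoxymethoxy)phenyl]ethyl}phenoxy)benzaldehyde
Conditions: CuI (10 mol %), picolinic acid (20 mol %), K3PO4 (2 equiv), DMSO, 100 °C, 24 h; excess 12 recovered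
Reagents that add atoms: none
Why: In this Ullmann-type diaryl ether coupling the two C–Br bonds are equivalent, so either gives the same product, the excess of 12 holds the reaction at mono-coupling, and the aryl chloride is inert to monovalent copper at this temperature.

Step 7
Reactants: 14 dialdehyde
Product: 17 18-membered CH2-NH-CH2-bridged azacyclophane (Br/OMOM on ring A; Cl on ring C), via amino aldehyde 15 (not isolated), via macrocyclic aldimine 16 (not isolated)
Conditions: NH4OAc (10 equiv), NaBH(OAc)3 (4 equiv), ClCH2CH2Cl/THF 1:1, 14 added by syringe pump over 12 h (final 1 mM), rt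
Reagents that add atoms: ammonium acetate, [NH4+].CC([O-])=O
Why: This is a double reductive amination in which the first-formed primary benzylic amine is a far better imine partner than the sparingly soluble ammonia, so aldehydes go on to the dialkylamine under these conditions, and at 1 mM the second C–N bond forms intramolecularly.

Step 8
Reactants: 17 18-membered azacyclophane
Product: 19 17-membered bis(bibenzyl) macrocycle (Br/OMOM on ring A; Cl on ring C), via macrocyclic isodiazene 18 (not isolated)
Conditions: N-(benzyloxy)-N-(pivaloyloxy)-4-(trifluoromethyl)benzamide (1.5 equiv), THF (5 mM), 45 °C, 24 h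
Reagents that add atoms: none
Why: Proposed new method: ring contraction of a macrocyclic secondary dibenzylamine by nitrogen deletion, a substrate class on which this reactivity has not been shown. The N–H attacks the anomeric amide nitrogen and displaces pivalate. A 1,2-shift of benzyloxy from N to the acyl carbon then releases the benzyl ester and isodiazene 18. Isodiazene 18 loses N2 by stepwise homolysis, not by a concerted extrusion. The two benzylic radicals are born as a tethered singlet pair about 2.5 Å apart and carry no β-hydrogen, so they cannot disproportionate or diffuse apart. They collapse to the CH2–CH2 bond of the 17-membered ring, and C–Br, C–Cl, the MOM acetal and the diaryl ethers take no part. The closest known reaction type is anomeric-amide nitrogen deletion of acyclic dibenzylamines and of small-ring benzylic amines.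

Step 9
Reactants: 19 17-membered bis(bibenzyl) macrocycle
Product: 21 target CNP0290892.0, via central-O-MOM ether of the target 20 (not isolated)
Conditions: Pd2(dba)3 (5 mol %), tBuXPhos (20 mol %), KOH (8 equiv), 1,4-dioxane/H2O 1:1, 100 °C, 16 h; then 3 M HCl, MeOH, 50 °C, 2 h
Reagents that add atoms: potassium hydroxide, [K+].[OH-]
Why: Palladium-catalysed hydroxylation of aryl halides turns both C–Br and C–Cl into phenoxides while the MOM group keeps ring A from becoming an oxidisable, chelating catecholate, and acid hydrolysis of the acetal in the same flask then frees the third OH.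

## Compound list

1 | p-cresol | Cc1ccc(O)cc1 | starting material
2 | 2,6-dibromo-4-methylphenol | Cc1cc(Br)c(O)c(Br)c1 | intermediate
3 | 2,6-dibromo-4-(bromomethyl)phenol | BrCc1cc(Br)c(O)c(Br)c1 | intermediate
4 | o-cresol | Cc1ccccc1O | starting material
5 | dipotassium o-cresol dianion (O,benzylic-C) | [K+].[K+].[CH2-]c1ccccc1[O-] | intermediate
6 | 2,6-dibromo-4-methylidenecyclohexa-2,5-dien-1-one | C=C1C=C(Br)C(=O)C(Br)=C1 | intermediate
7 | 2,6-dibromo-4-[2-(2-hydroxyphenyl)ethyl]phenol | Oc1ccccc1CCc1cc(Br)c(O)c(Br)c1 | intermediate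
8 | 1-chloro-2-fluorobenzene | Fc1ccccc1Cl | starting material
9 | 3-chloro-2-fluorophenyllithium | [Li]c1cccc(Cl)c1F | intermediate
10 | 3-chloro-2-fluorobenzaldehyde | O=Cc1cccc(Cl)c1F | intermediate
11 | 3-chloro-2-{2-[2-(3,5-dibromo-4-hydroxyphenyl)ethyl]phenoxy}benzaldehyde | O=Cc1cccc(Cl)c1Oc1ccccc1CCc1cc(Br)c(O)c(Br)c1 | intermediate
12 | 3-chloro-2-(2-{2-[3,5-dibromo-4-(methoxymethoxy)phenyl]ethyl}phenoxy)benzaldehyde | O=Cc1cccc(Cl)c1Oc1ccccc1CCc1cc(Br)c(OCOC)c(Br)c1 | intermediate
13 | 4-hydroxybenzaldehyde | O=Cc1ccc(O)cc1 | intermediate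
14 | 3-chloro-2-(2-{2-[3-bromo-5-(4-formylphenoxy)-4-(methoxymethoxy)phenyl]ethyl}phenoxy)benzaldehyde | O=Cc1ccc(cc1)Oc1cc(CCc2ccccc2Oc2c(Cl)cccc2C=O)cc(Br)c1OCOC | intermediate
15 | amino aldehyde (ring C CH2NH2, ring B CHO) | O=Cc1ccc(cc1)Oc1cc(CCc2ccccc2Oc2c(Cl)cccc2CN)cc(Br)c1OCOC | intermediate
16 | macrocyclic (E)-aldimine (ring B CH=N–CH2 ring C) | Brc1cc2cc(c1OCOC)Oc1ccc(cc1)/C=N/Cc1cccc(Cl)c1Oc1ccccc1CC2 | intermediate
17 | 18-membered azacyclophane: target skeleton with CH2–NH–CH2 in place of the B–C ethano bridge, Br for the outer ring A OH, OMOM for the central ring A OH, Cl for the ring C OH | Brc1cc2cc(c1OCOC)Oc1ccc(cc1)CNCc1cccc(Cl)c1Oc1ccccc1CC2 | intermediate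
18 | macrocyclic isodiazene (1,1-diazene) of 17 | Brc1cc2cc(c1OCOC)Oc1ccc(cc1)C[N+](=[N-])Cc1cccc(Cl)c1Oc1ccccc1CC2 | intermediate
19 | 17-membered bis(bibenzyl) macrocycle: target skeleton with Br (outer ring A position), OMOM (central ring A position), Cl (ring C) | Brc1cc2cc(c1OCOC)Oc1ccc(cc1)CCc1cccc(Cl)c1Oc1ccccc1CC2 | intermediate
20 | central-O-MOM ether of the target | Oc1cc2cc(c1OCOC)Oc1ccc(cc1)CCc1cccc(O)c1Oc1ccccc1CC2 | intermediate
21 | CNP0290892.0 | Oc1cc2cc(c1O)Oc1ccc(cc1)CCc1cccc(O)c1Oc1ccccc1CC2 | target

## Step count and risks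

Total steps: 9. Longest linear sequence: 7 (steps 1, 2, 4, 6, 7, 8, 9).

**Step 2 (quinone methide alkylation).** Quinone methide 6 may polymerise, or the superbasic carbanion may attack the C–Br bonds.
- The fallback sets out from 1 and comes back at 7.
- p-Cresol 1 is taken with four equivalents of Br2 (1,2-dichlorobenzene, 35 °C then 160 °C) to 2,6-dibromo-4-(dibromomethyl)phenol F1.
- Water at 100 °C hydrolyses this to the bench-stable 3,5-dibromo-4-hydroxybenzaldehyde F2.
- Dianion 5 (3 equiv) adds 1,2 to the carbonyl group to give racemic 2,6-dibromo-4-[1-hydroxy-2-(2-hydroxyphenyl)ethyl]phenol F3.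
- Ionic hydrogenation (Et3SiH, CF3CO2H, CH2Cl2, 0 °C) removes the para-hydroxybenzylic OH to give 7.
- No free quinone methide ever meets the carbanion.

**Step 7 (ammonia macrocyclisation).** Oligomers or the open bis(primary amine) may win over ring closure.
- The fallback sets out from 14 and comes back at 17.
- Dialdehyde 14 is closed with one equivalent of allylamine (NaBH(OAc)3, ClCH2CH2Cl, 1 mM) to the N-allyl azacyclophane F4.
- Here the second C–N bond forms through a tertiary iminium ion, so the nitrogen cannot be alkylated further.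
- RhCl(PPh3)3 (5 mol %) in MeCN/H2O at reflux isomerises the allyl group to the enamine, which hydrolyses to 17.

**Step 8 (new nitrogen-deletion ring contraction).** The isodiazene may be diverted, or the diradical may be trapped before closure.
- The fallback uses only known chemistry, keeps a ring contraction, sets out from 14 and comes back at 19.
- NaBH4 reduces 14 to the bis(benzylic alcohol) F5.
- CBr4/PPh3 gives the bis(benzylic bromide) F6.
- Na2S·9H2O under high dilution closes the 18-membered thia-bridged macrocycle F7.
- mCPBA (2.2 equiv) gives the macrocyclic sulfone F8.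
- Ramberg–Bäcklund ring contraction (KOH on Al2O3, CBr2F2, t-BuOH/CH2Cl2) expels the SO2 unit and gives the 17-membered macrocyclic stilbene F9 (E/Z mixture).
- Diimide (TsNHNH2, NaOAc, THF/H2O, reflux) saturates F9 to 19 without touching C–Br or C–Cl.

## Further compounds

F1 | step 2 | 2,6-dibromo-4-(dibromomethyl)phenol | BrC(Br)c1cc(Br)c(O)c(Br)c1
F2 | step 2 | 3,5-dibromo-4-hydroxybenzaldehyde | O=Cc1cc(Br)c(O)c(Br)c1
F3 | step 2 | 2,6-dibromo-4-[1-hydroxy-2-(2-hydroxyphenyl)ethyl]phenol (racemic) | OC(Cc1ccccc1O)c1cc(Br)c(O)c(Br)c1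
F4 | step 7 | N-allyl azacyclophane | Brc1cc2cc(c1OCOC)Oc1ccc(cc1)CN(CC=C)Cc1cccc(Cl)c1Oc1ccccc1CC2
F5 | step 8 | bis(benzylic alcohol) from 14 | OCc1ccc(cc1)Oc1cc(CCc2ccccc2Oc2c(Cl)cccc2CO)cc(Br)c1OCOC
F6 | step 8 | bis(benzylic bromide) | BrCc1ccc(cc1)Oc1cc(CCc2ccccc2Oc2c(Cl)cccc2CBr)cc(Br)c1OCOC
F7 | step 8 | 18-membered thia-bridged macrocycle | Brc1cc2cc(c1OCOC)Oc1ccc(cc1)CSCc1cccc(Cl)c1Oc1ccccc1CC2
F8 | step 8 | macrocyclic sulfone | Brc1cc2cc(c1OCOC)Oc1ccc(cc1)CS(=O)(=O)Cc1cccc(Cl)c1Oc1ccccc1CC2
F9 | step 8 | 17-membered macrocyclic stilbene (E/Z mixture) | Brc1cc2cc(c1OCOC)Oc1ccc(cc1)C=Cc1cccc(Cl)c1Oc1ccccc1CC2
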